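**Plan**

- The last disconnection removes four O-alkyl groups (one ethyl, three methyl). Before it, ring A of flavone 1 (the half linked through its 4'-oxygen) is cut at C4a–C5, C5–C6, C7–C8 and C8–C8a, giving a 6-aryl-4-pyranon-2-yl diazomethyl ketone and ethoxyacetylene.
- Enabling feature: ring A of flavone 1 (C4a, C5, C6, C7, C8, C8a) is a benzene ring with oxygen at C5 and C7 and hydrogen at C6 and C8, fused to pyranone ring C across the C4a–C8a bond. This is the pattern a vinylketene–alkoxyalkyne benzannulation delivers.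
- The pyranone (future ring C of flavone 1) is cut at O1–C8a (cyclodehydration), C4a–C8a (Claisen with diethyl oxalate) and C3–C4 (Claisen with ethyl acetate). Then the diaryl ether C4'–O bond (SNAr) and the C8''–O bond of flavone 2 are cut.
- Forward: trimethylapigenin (flavone 2, all three rings present) is oxygenated at C8, joined to 4-fluoroacetophenone, extended to the pyranone acid, converted to the diazoketone, benzannulated (ring A of flavone 1 forms last) and dealkylated.
- Stereochemistry: the target has no stereocentre and no hindered axis, so nothing has to be set.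

Key step: step 9

Notation: ArO– = [5,7-dimethoxy-2-(4-methoxyphenyl)-4-oxo-4H-chromen-8-yl]oxy. The monocyclic pyranone is numbered O1, C2 (carbonyl substituent), C3, C4 (C=O), C5, C6 (aryl).
Assumption: ethereal diazomethane is freshly generated from N-methyl-N-nitroso-p-toluenesulfonamide and KOH; ethoxyacetylene is used as its commercial hexane solution.

Step 1
Reactants: 1 4',5,7-trimethoxyflavone
Product: 2 8-iodo-5,7-dimethoxy-2-(4-methoxyphenyl)-4H-chromen-4-one
Conditions: NIS (1.05 equiv), TFA (cat.), MeCN, rt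
Reagents that add atoms: N-iodosuccinimide, O=C1CCC(=O)N1I
Why: Electrophilic aromatic iodination should occur on the electron-rich ring A at C8 (activated by the C7 methoxy group and the ring oxygen, less hindered than C6 between two methoxy groups), while the anisyl ring is deactivated by the conjugated pyranone.

Step 2
Reactants: 2 8-iodo-5,7-dimethoxy-2-(4-methoxyphenyl)-4H-chromen-4-one
Product: 3 5,7-dimethoxy-2-(4-methoxyphenyl)-8-(4,4,5,5-tetramethyl-1,3,2-dioxaborolan-2-yl)-4H-chromen-4-one
Conditions: B2pin2, PdCl2(dppf)·CH2Cl2 (5 mol %), KOAc, 1,4-dioxane, 90 °C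
Reagents that add atoms: bis(pinacolato)diboron, CC1(C)OB(OC1(C)C)B1OC(C)(C)C(C)(C)O1
Why: Miyaura borylation (oxidative addition of zerovalent palladium into the C–I bond, acetate-assisted transmetalation, reductive elimination) is an established way to flavone 8-boronates.

Step 3
Reactants: 3 the flavone 8-pinacolboronate
Product: 4 8-hydroxy-5,7-dimethoxy-2-(4-methoxyphenyl)-4H-chromen-4-one
Conditions: NaBO3·4H2O, THF/H2O (1:1), rt
Reagents that add atoms: sodium perborate NaBO3·4H2O (peroxoborate dimer), [Na+].[Na+].O[B-]1(O)OO[B-](O)(O)OO1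
Why: Boronate oxidation (1,2-shift of the aryl group from boron to peroxide oxygen, then hydrolysis) is a standard arylboronate-to-phenol conversion, and the weakly basic medium should leave the flavone intact.

Step 4
Reactants: 4 8-hydroxy-5,7-dimethoxy-2-(4-methoxyphenyl)-4H-chromen-4-one; 5 4-fluoroacetophenone
Product: 6 8-(4-acetylphenoxy)-5,7-dimethoxy-2-(4-methoxyphenyl)-4H-chromen-4-one
Conditions: K2CO3, DMF, 120 °C
Reagents that add atoms: none
Why: Nucleophilic aromatic substitution (SNAr): the phenoxide of 4 displaces fluoride para to the acetyl group through a Meisenheimer intermediate, the usual diaryl ether synthesis with 4-fluoroacetophenone.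

Step 5
Reactants: 6 8-(4-acetylphenoxy)-5,7-dimethoxy-2-(4-methoxyphenyl)-4H-chromen-4-one; 7 ethyl acetate
Product: 8 1-[4-(ArO)phenyl]butane-1,3-dione
Conditions: NaH (3 equiv), EtOAc (5 equiv), EtOH (cat.), THF, 0 → 60 °C; 1 M HCl
Reagents that add atoms: none
Why: Crossed Claisen condensation of the methyl ketone enolate with ethyl acetate is driven by formation of the stabilised diketonate, and flavone 2 has no C–H acidic toward NaH.

Step 6
Reactants: 8 1-[4-(ArO)phenyl]butane-1,3-dione; 9 diethyl oxalate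
Product: 11 ethyl 6-[4-(ArO)phenyl]-4-oxo-4H-pyran-2-carboxylate, via triketo ester 10 (not isolated)
Conditions: NaH (4 equiv), (CO2Et)2 (1.5 equiv), THF, 0 °C → reflux; 1 M HCl; then p-TsOH·H2O (cat.), toluene, 80 °C
Reagents that add atoms: none
Why: Claisen condensation at the terminal methyl group of the β-diketone under excess NaH (the classical route from aroylacetones to 6-arylcomanic esters) gives the 1,3,5-triketone, whose acid-catalysed cyclodehydration can only close the six-membered 4-pyranone.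

Step 7
Reactants: 11 ethyl 6-[4-(ArO)phenyl]-4-oxo-4H-pyran-2-carboxylate
Product: 12 6-[4-(ArO)phenyl]-4-oxo-4H-pyran-2-carboxylic acid
Conditions: LiOH·H2O (1.2 equiv), THF/H2O, 0 °C; 1 M HCl to pH 2
Reagents that add atoms: lithium hydroxide, [Li+].[OH-]
Why: Saponification of this activated ester should be fast at 0 °C with near-stoichiometric hydroxide, as for chromone-2-carboxylates, and acidification recloses any ring-opened pyranone.

Step 8
Reactants: 12 6-[4-(ArO)phenyl]-4-oxo-4H-pyran-2-carboxylic acid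
Product: 14 2-diazo-1-{6-[4-(ArO)phenyl]-4-oxo-4H-pyran-2-yl}ethanone, via isobutyl carbonic anhydride 13 (not isolated)
Conditions: iBuOCOCl, N-methylmorpholine, THF, −15 °C; then CH2N2 (3 equiv), Et2O, −15 °C → rt; AcOH quench
Reagents that add atoms: diazomethane, C=[N+]=[N-]
Why: Arndt–Eistert-type acylation of diazomethane through the mixed carbonic anhydride avoids chlorinating agents that would turn the pyranone and flavone carbonyls into chloropyrylium salts, and diazomethane should attack the more electrophilic acyl carbonyl.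

Step 9
Reactants: 14 2-diazo-1-{6-[4-(ArO)phenyl]-4-oxo-4H-pyran-2-yl}ethanone; 15 ethoxyacetylene
Product: 20 7-ethoxy-5-hydroxy-2-[4-(ArO)phenyl]-4H-chromen-4-one, via pyranonylketene 16 (not isolated), via ethoxycyclobutenone 17 (not isolated), via dienylketene 18 (not isolated), via chromenedione keto tautomer 19 (not isolated)
Conditions: ethoxyacetylene (3 equiv), degassed ClCH2CH2Cl, blue LEDs (450 nm), rt; then 80 °C
Reagents that add atoms: none
Why: Proposed new method: Visible-light Wolff rearrangement of 14 expels N2 and shifts the pyranonyl group to the former diazo carbon to give ketene 16, the nucleophilic CH terminus of ethoxyacetylene adds to the ketene carbon in a regioselective [2+2] cycloaddition to give 3-ethoxycyclobutenone 17, and warming causes reversible 4π electrocyclic opening to dienylketene 18. Ring A then closes by thermal disrotatory 6π electrocyclisation of 18 onto pyranone C3, and the resulting dione 19 tautomerises to the chelated 5-hydroxychromone 20. The closest known reaction is the second-generation Danheiser benzannulation of aryl and heteroaryl diazomethyl ketones with alkoxy- and siloxyalkynes, in which an arene C=C bond plays the part taken here by the pyranone C2=C3 bond. No stereocentre remains in 20, since the sp3 centres of 17 and 19 are transient and racemic. The selectivity needed is regiochemical: the polarisation of the ynol ether puts OEt at C7, meta to the new C5 hydroxyl, and closure can occur only at C3 because the other neighbour of C2 is the ring oxygen. Blue light is chosen so that only the diazoketone absorbs and the 4-pyranone and flavone chromophores stay unexcited, and the hydrogen bond from the new 5-OH to C4=O should protect it from acylation by 16.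

Step 10
Reactants: 20 7-ethoxy-5-hydroxy-2-[4-(ArO)phenyl]-4H-chromen-4-one
Product: 21 lanaroflavone
Conditions: BBr3 (12 equiv), CH2Cl2, −78 °C → rt (40 °C if needed); MeOH then H2O
Reagents that add atoms: none
Why: Exhaustive ether cleavage with BBr3 (Lewis acid complexation, then SN2 attack of bromide on the O-alkyl carbon) should remove the ethyl and three methyl groups but not cleave the diaryl ether, and the anhydrous medium should not open the pyranone rings, so no Wessely–Moser-type isomerisation of the 8-aryloxy unit is expected.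

**Compound list**

1 | 4',5,7-trimethoxyflavone (5,7-dimethoxy-2-(4-methoxyphenyl)-4H-chromen-4-one) | COc1ccc(cc1)-c1cc(=O)c2c(OC)cc(OC)cc2o1 | starting material
2 | 8-iodo-5,7-dimethoxy-2-(4-methoxyphenyl)-4H-chromen-4-one | COc1ccc(cc1)-c1cc(=O)c2c(OC)cc(OC)c(I)c2o1 | intermediate
3 | 5,7-dimethoxy-2-(4-methoxyphenyl)-8-(4,4,5,5-tetramethyl-1,3,2-dioxaborolan-2-yl)-4H-chromen-4-one | COc1ccc(cc1)-c1cc(=O)c2c(OC)cc(OC)c(B3OC(C)(C)C(C)(C)O3)c2o1 | intermediate
4 | 8-hydroxy-5,7-dimethoxy-2-(4-methoxyphenyl)-4H-chromen-4-one | COc1ccc(cc1)-c1cc(=O)c2c(OC)cc(OC)c(O)c2o1 | intermediate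
5 | 4-fluoroacetophenone | CC(=O)c1ccc(F)cc1 | starting material
6 | 8-(4-acetylphenoxy)-5,7-dimethoxy-2-(4-methoxyphenyl)-4H-chromen-4-one | CC(=O)c1ccc(Oc2c(OC)cc(OC)c3c(=O)cc(oc23)-c2ccc(OC)cc2)cc1 | intermediate
7 | ethyl acetate | CCOC(C)=O | starting material
8 | 1-(4-{[5,7-dimethoxy-2-(4-methoxyphenyl)-4-oxo-4H-chromen-8-yl]oxy}phenyl)butane-1,3-dione | CC(=O)CC(=O)c1ccc(Oc2c(OC)cc(OC)c3c(=O)cc(oc23)-c2ccc(OC)cc2)cc1 | intermediate
9 | diethyl oxalate | CCOC(=O)C(=O)OCC | starting material
10 | ethyl 6-(4-{[5,7-dimethoxy-2-(4-methoxyphenyl)-4-oxo-4H-chromen-8-yl]oxy}phenyl)-2,4,6-trioxohexanoate | CCOC(=O)C(=O)CC(=O)CC(=O)c1ccc(Oc2c(OC)cc(OC)c3c(=O)cc(oc23)-c2ccc(OC)cc2)cc1 | intermediate (not isolated)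
11 | ethyl 6-(4-{[5,7-dimethoxy-2-(4-methoxyphenyl)-4-oxo-4H-chromen-8-yl]oxy}phenyl)-4-oxo-4H-pyran-2-carboxylate | CCOC(=O)c1cc(=O)cc(o1)-c1ccc(Oc2c(OC)cc(OC)c3c(=O)cc(oc23)-c2ccc(OC)cc2)cc1 | intermediate
12 | 6-(4-{[5,7-dimethoxy-2-(4-methoxyphenyl)-4-oxo-4H-chromen-8-yl]oxy}phenyl)-4-oxo-4H-pyran-2-carboxylic acid | OC(=O)c1cc(=O)cc(o1)-c1ccc(Oc2c(OC)cc(OC)c3c(=O)cc(oc23)-c2ccc(OC)cc2)cc1 | intermediate
13 | mixed anhydride of acid 12 with isobutyl hydrogen carbonate | CC(C)COC(=O)OC(=O)c1cc(=O)cc(o1)-c1ccc(Oc2c(OC)cc(OC)c3c(=O)cc(oc23)-c2ccc(OC)cc2)cc1 | intermediate (not isolated)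
14 | 2-diazo-1-[6-(4-{[5,7-dimethoxy-2-(4-methoxyphenyl)-4-oxo-4H-chromen-8-yl]oxy}phenyl)-4-oxo-4H-pyran-2-yl]ethanone | [N-]=[N+]=CC(=O)c1cc(=O)cc(o1)-c1ccc(Oc2c(OC)cc(OC)c3c(=O)cc(oc23)-c2ccc(OC)cc2)cc1 | intermediate
15 | ethoxyacetylene | C#COCC | starting material
16 | [6-(4-{[5,7-dimethoxy-2-(4-methoxyphenyl)-4-oxo-4H-chromen-8-yl]oxy}phenyl)-4-oxo-4H-pyran-2-yl]ketene | O=C=Cc1cc(=O)cc(o1)-c1ccc(Oc2c(OC)cc(OC)c3c(=O)cc(oc23)-c2ccc(OC)cc2)cc1 | intermediate (not isolated)
17 | 3-ethoxy-4-(6-aryl-4-oxo-4H-pyran-2-yl)cyclobut-2-en-1-one, racemic, aryl = 4-(ArO)phenyl | CCOC1=CC(=O)C1c1cc(=O)cc(o1)-c1ccc(Oc2c(OC)cc(OC)c3c(=O)cc(oc23)-c2ccc(OC)cc2)cc1 | intermediate (not isolated)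
18 | (3E)-3-ethoxy-4-(6-aryl-4-oxo-4H-pyran-2-yl)buta-1,3-dien-1-one, ketenyl group cis to the pyranonyl group, aryl = 4-(ArO)phenyl | O=C=C/C(OCC)=C\c1cc(=O)cc(o1)-c1ccc(Oc2c(OC)cc(OC)c3c(=O)cc(oc23)-c2ccc(OC)cc2)cc1 | intermediate (not isolated)
19 | 7-ethoxy-2-[4-(ArO)phenyl]-4aH-chromene-4,5-dione, racemic keto tautomer of 20 | CCOC1=CC(=O)C2C(=O)C=C(OC2=C1)c1ccc(Oc2c(OC)cc(OC)c3c(=O)cc(oc23)-c2ccc(OC)cc2)cc1 | intermediate (not isolated)
20 | 7-ethoxy-5-hydroxy-2-(4-{[5,7-dimethoxy-2-(4-methoxyphenyl)-4-oxo-4H-chromen-8-yl]oxy}phenyl)-4H-chromen-4-one | CCOc1cc(O)c2c(=O)cc(oc2c1)-c1ccc(Oc2c(OC)cc(OC)c3c(=O)cc(oc23)-c2ccc(OC)cc2)cc1 | intermediate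
21 | lanaroflavone | O=c1cc(-c2ccc(Oc3c(O)cc(O)c4c(=O)cc(-c5ccc(O)cc5)oc34)cc2)oc2cc(O)cc(O)c12 | target

**Step count and risks**

Total step count: 10. Longest linear sequence: 10 steps (1 → 21).

Steps most likely to fail:

1. Step 9 (key benzannulation). The ketene may be consumed by dimerisation or other side reactions before the ynol ether traps it, or the 6π closure onto the cross-conjugated pyranone may not compete with decomposition of the cyclobutenone and dienylketene. The fallback uses only known flavone chemistry and sets out from 4. SNAr with 4-fluorobenzaldehyde (K2CO3, DMF, 110 °C) should give 4-{[5,7-dimethoxy-2-(4-methoxyphenyl)-4-oxo-4H-chromen-8-yl]oxy}benzaldehyde F1. Claisen–Schmidt condensation with commercial 2'-hydroxy-4',6'-dimethoxyacetophenone (KOH, EtOH, rt) should give the 2'-hydroxychalcone F2. Oxidative cyclisation (iodine cat., DMSO, 130 °C) should give penta-O-methyl-lanaroflavone F3. BBr3 (CH2Cl2, −78 °C → rt) then returns to the route at 21.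

2. Step 8 (diazoketone formation). Diazomethane may add as a 1,3-dipole across the doubly activated pyranone C2=C3 bond, or attack the carbonate carbonyl so that the acid is lost as its methyl ester. The fallback replaces acylation of diazomethane by diazo transfer and sets out from 12. Amide coupling (MeNHOMe·HCl, EDC·HCl, HOBt, iPr2NEt, CH2Cl2) should give the N-methoxy-N-methylamide F4. MeMgBr (THF, −78 °C) should give 2-acetyl-6-[4-(ArO)phenyl]-4H-pyran-4-one F5. Deprotonation with LiN(SiMe3)2 (THF, −78 °C) and trifluoroacetylation with CF3CO2CH2CF3 should give the trifluoroacetyl diketone F6, which is not isolated. Treatment with MsN3, Et3N and H2O in MeCN (detrifluoroacetylative diazo transfer) returns to the route at 14.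

3. Step 6 (oxalate Claisen and cyclodehydration). Acylation may occur at the central carbon or on oxygen instead of the terminal methyl group, or the diketone may undergo base-induced retro-Claisen cleavage under the strongly basic conditions. The fallback replaces the base-mediated Claisen by a Lewis-acid acylation of a preformed dienol ether and sets out from 8. Soft enolisation (TMSOTf 2.2 equiv, Et3N, CH2Cl2, 0 °C) should give the 1,3-bis(trimethylsilyloxy)-1,3-diene F7. Mukaiyama-type acylation at its terminal carbon with ethyl chlorooxoacetate (CH2Cl2, −78 °C → rt, TMSOTf cat.) should give triketo ester 10 after aqueous work-up. p-TsOH·H2O in toluene at 80 °C returns to the route at 11.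

**Further compounds**

F1 | step 9 | 4-{[5,7-dimethoxy-2-(4-methoxyphenyl)-4-oxo-4H-chromen-8-yl]oxy}benzaldehyde | O=Cc1ccc(Oc2c(OC)cc(OC)c3c(=O)cc(oc23)-c2ccc(OC)cc2)cc1
F2 | step 9 | (E)-1-(2-hydroxy-4,6-dimethoxyphenyl)-3-[4-(ArO)phenyl]prop-2-en-1-one | COc1cc(O)c(C(=O)/C=C/c2ccc(Oc3c(OC)cc(OC)c4c(=O)cc(oc34)-c3ccc(OC)cc3)cc2)c(OC)c1
F3 | step 9 | penta-O-methyl-lanaroflavone (5,7-dimethoxy-2-[4-(ArO)phenyl]-4H-chromen-4-one) | COc1cc(OC)c2c(=O)cc(oc2c1)-c1ccc(Oc2c(OC)cc(OC)c3c(=O)cc(oc23)-c2ccc(OC)cc2)cc1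
F4 | step 8 | N-methoxy-N-methyl-6-[4-(ArO)phenyl]-4-oxo-4H-pyran-2-carboxamide | CON(C)C(=O)c1cc(=O)cc(o1)-c1ccc(Oc2c(OC)cc(OC)c3c(=O)cc(oc23)-c2ccc(OC)cc2)cc1
F5 | step 8 | 2-acetyl-6-[4-(ArO)phenyl]-4H-pyran-4-one | CC(=O)c1cc(=O)cc(o1)-c1ccc(Oc2c(OC)cc(OC)c3c(=O)cc(oc23)-c2ccc(OC)cc2)cc1
F6 | step 8 | 4,4,4-trifluoro-1-{6-[4-(ArO)phenyl]-4-oxo-4H-pyran-2-yl}butane-1,3-dione | O=C(CC(=O)C(F)(F)F)c1cc(=O)cc(o1)-c1ccc(Oc2c(OC)cc(OC)c3c(=O)cc(oc23)-c2ccc(OC)cc2)cc1
F7 | step 6 | (Z)-1-[4-(ArO)phenyl]-1,3-bis(trimethylsilyloxy)buta-1,3-diene | C=C(O[Si](C)(C)C)/C=C(\O[Si](C)(C)C)c1ccc(Oc2c(OC)cc(OC)c3c(=O)cc(oc23)-c2ccc(OC)cc2)cc1
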